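**Retrosynthetic overview**
1. Target 16 ⇐ two late epoxidations of bis-angelate 14: a Shi epoxidation of the side-chain alkene, then a peracid epoxidation of the ring alkene.
2. 14 ⇐ one double Mitsunobu reaction with angelic acid on triol 12, inverting C5 and C8 and leaving C6–OH free.
3. 12 ⇐ catalytic asymmetric Nozaki–Hiyama–Kishi coupling of ring enol triflate 8 with 4-methylpent-3-enal 10 (C7–C8 bond).
4. 8 ⇐ methyl ketone 6 ⇐ Stille acetylation and copper hydride 1,4-reduction of iododiene diol 2.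
5. 2 ⇐ toluene-dioxygenase cis-dihydroxylation of 4-iodotoluene 1. The carbocycle comes from the arene; the side-chain oxirane is closed next and the ring oxirane last.

Assumption: locants are ring C1 (bears the side chain), C2 (CH2), C3/C4 (oxirane, methyl on C4), C5 (angelate), C6 (OH) and chain C7 (=CH2), C8 (angelate), C9, C10/C11 (oxirane); the recombinant dioxygenase strain is accessible, and aldehyde 10 is made fresh because it is not reliably stocked.

**Step 1**
Reactants: 1 4-iodotoluene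
Product: 2 (1S,2S)-3-iodo-6-methylcyclohexa-3,5-diene-1,2-diol
Conditions: E. coli JM109(pDTG601A) whole cells (toluene dioxygenase), IPTG, glucose feed, air, phosphate buffer pH 7.2, 30 °C; EtOAc extraction; recrystallise
Reagents that add atoms: dioxygen, O=O
Why: Toluene-dioxygenase arene cis-dihydroxylation breaks the aromaticity and adds O2 to the 2,3-bond from the face dictated by the larger iodine (same sense as in halobenzene diols), so both carbinol centres are set as (1S,2S) in an expected 80–90% ee, raised by recrystallisation and finally purged as a diastereomer after step 6.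

**Step 2**
Reactants: 2 (1S,2S)-3-iodo-6-methylcyclohexa-3,5-diene-1,2-diol; 3 tributyl(1-ethoxyvinyl)stannane
Product: 5 1-[(5S,6R)-5,6-dihydroxy-4-methylcyclohexa-1,3-dien-1-yl]ethan-1-one, via ethoxyvinyl diene diol 4 (not isolated)
Conditions: Pd2(dba)3 (2.5 mol%), AsPh3 (20 mol%), CuI (10 mol%), NMP, 23 °C; then 0.5 M aq. oxalic acid, THF, 0 °C
Reagents that add atoms: tributyl(1-ethoxyvinyl)stannane 3, CCCC[Sn](CCCC)(CCCC)C(=C)OCC; water, O
Why: Stille cross-coupling of the alkenyl iodide on zerovalent palladium at room temperature (so the sensitive diene diol does not aromatise), followed by mild enol ether hydrolysis to the methyl ketone, with no stereocentre touched.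

**Step 3**
Reactants: 5 1-[(5S,6R)-5,6-dihydroxy-4-methylcyclohexa-1,3-dien-1-yl]ethan-1-one
Product: 6 1-[(1S,5S,6R)-5,6-dihydroxy-4-methylcyclohex-3-en-1-yl]ethan-1-one
Conditions: [(Ph3P)CuH]6 (0.4 equiv), H2O (3 equiv), THF, 23 °C; then DBU (0.1 equiv), CH2Cl2, 23 °C
Reagents that add atoms: none
Why: Copper hydride 1,4-conjugate reduction delivers hydride to C2 of the ketone-conjugated alkene (1,6-addition is disfavoured by the fully substituted C4), and DBU equilibration of the new α-centre puts the acetyl group equatorial and trans to C6–OH, which fixes C1 (a useful excess of the trans isomer is expected and the minor epimer can be re-equilibrated).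

**Step 4**
Reactants: 6 1-[(1S,5S,6R)-5,6-dihydroxy-4-methylcyclohex-3-en-1-yl]ethan-1-one
Product: 8 1-[(1S,5S,6R)-4-methyl-5,6-bis(triethylsilyloxy)cyclohex-3-en-1-yl]ethenyl trifluoromethanesulfonate, via bis-triethylsilyl ketone 7 (not isolated)
Conditions: Et3SiCl, imidazole, DMAP (cat.), CH2Cl2, 0 to 23 °C; filter, concentrate; then KN(SiMe3)2, THF, −78 °C; PhNTf2, −78 to 0 °C; aq. NH4Cl
Reagents that add atoms: chlorotriethylsilane, CC[Si](Cl)(CC)CC; N-phenylbis(trifluoromethanesulfonimide), O=S(=O)(N(c1ccccc1)S(=O)(=O)C(F)(F)F)C(F)(F)F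
Why: Silyl protection, then kinetic enolisation of the methyl ketone on the methyl side and O-triflation (enol triflate formation) give the 1,1-disubstituted alkenyl triflate without disturbing C1, because the hindered methine is much slower to deprotonate at −78 °C.

**Step 5**
Reactants: 9 4-methylpent-3-en-1-ol
Product: 10 4-methylpent-3-enal
Conditions: Dess–Martin periodinane, NaHCO3, CH2Cl2, 0 °C; used at once as a cold solution
Reagents that add atoms: none
Why: Dess–Martin oxidation under buffered, cold conditions gives the β,γ-unsaturated aldehyde without migration of the alkene into conjugation.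

**Step 6**
Reactants: 8 1-[(1S,5S,6R)-4-methyl-5,6-bis(triethylsilyloxy)cyclohex-3-en-1-yl]ethenyl trifluoromethanesulfonate; 10 4-methylpent-3-enal
Product: 12 (1R,2S,6R)-6-[(3R)-3-hydroxy-6-methylhepta-1,5-dien-2-yl]-3-methylcyclohex-3-ene-1,2-diol, via tris-triethylsilyl ether 11 (not isolated)
Conditions: CrCl2 (10 mol%), Kishi oxazoline–sulfonamide ligand (12 mol%, enantiomer that gives the 3R carbinol), proton sponge (12 mol%), NiCl2(2,9-dimethyl-1,10-phenanthroline) (5 mol%), Mn powder, LiCl, Et3SiCl, MeCN, 23 °C; then Bu4NF, THF, 0 °C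
Reagents that add atoms: 4-methylpent-3-enal 10, CC(C)=CCC=O; chlorotriethylsilane, CC[Si](Cl)(CC)CC (stays only in 11)
Why: Catalytic asymmetric Nozaki–Hiyama–Kishi coupling, in which the alkenylchromium species formed by nickel insertion into the triflate adds to the aldehyde under control of the chiral sulfonamide ligand, sets C8 as R (so that step 7 inverts it to S), and fluoride then removes all three silyl groups; the C8 epimer and any material from the minor ring enantiomer are separated here as diastereomers.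

**Step 7**
Reactants: 12 (1R,2S,6R)-6-[(3R)-3-hydroxy-6-methylhepta-1,5-dien-2-yl]-3-methylcyclohex-3-ene-1,2-diol; 13 angelic acid
Product: 14 (1R,5R,6R)-6-hydroxy-2-methyl-5-[(3S)-6-methyl-3-{[(2Z)-2-methylbut-2-enoyl]oxy}hepta-1,5-dien-2-yl]cyclohex-2-en-1-yl (2Z)-2-methylbut-2-enoate
Conditions: angelic acid (3 equiv), PPh3 (3 equiv), DIAD (3 equiv), toluene, −20 to 23 °C
Reagents that add atoms: angelic acid 13, C/C=C(/C)C(=O)O
Why: Double Mitsunobu esterification displaces both allylic carbinols with inversion (C5 through the cis-diol dioxaphosphorane, which opens at the allylic carbon as in the cis- to trans-carveol inversion, and C8 by direct SN2), turning 5α-OH/8R-OH into the 5β/8S angelates while the non-allylic, doubly flanked C6–OH stays free and the Z acid is used only as a carboxylate nucleophile, so it should not isomerise.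

**Step 8**
Reactants: 14 (1R,5R,6R)-6-hydroxy-2-methyl-5-[(3S)-6-methyl-3-{[(2Z)-2-methylbut-2-enoyl]oxy}hepta-1,5-dien-2-yl]cyclohex-2-en-1-yl (2Z)-2-methylbut-2-enoate
Product: 15 (1R,5R,6R)-5-[(3S)-4-[(2R)-3,3-dimethyloxiran-2-yl]-3-{[(2Z)-2-methylbut-2-enoyl]oxy}but-1-en-2-yl]-6-hydroxy-2-methylcyclohex-2-en-1-yl (2Z)-2-methylbut-2-enoate
Conditions: Shi ketone from D-fructose (30 mol%), Oxone (2KHSO5·KHSO4·K2SO4, 1.4 equiv), K2CO3, Bu4NHSO4, MeCN/CH2(OMe)2/aq. Na2B4O7 buffer, −5 °C, short reaction time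
Reagents that add atoms: potassium peroxymonosulfate, [K+].[O-]S(=O)(=O)OO
Why: Shi asymmetric epoxidation, in which the dioxirane of the D-fructose-derived ketone attacks the electron-rich Me2C=CH alkene through the spiro transition state, is expected to give the 2R oxirane (C10), while the ring alkene and the 1,1-disubstituted alkene are deactivated by their allylic esters and the angelate alkenes are electron-poor.

**Step 9**
Reactants: 15 (1R,5R,6R)-5-[(3S)-4-[(2R)-3,3-dimethyloxiran-2-yl]-3-{[(2Z)-2-methylbut-2-enoyl]oxy}but-1-en-2-yl]-6-hydroxy-2-methylcyclohex-2-en-1-yl (2Z)-2-methylbut-2-enoate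
Product: 16 (1S,2S,3R,4R,6S)-4-[(3S)-4-[(2R)-3,3-dimethyloxiran-2-yl]-3-{[(2Z)-2-methylbut-2-enoyl]oxy}but-1-en-2-yl]-3-hydroxy-1-methyl-7-oxabicyclo[4.1.0]heptan-2-yl (2Z)-2-methylbut-2-enoate
Conditions: mCPBA (1.1 equiv), NaHCO3, CH2Cl2, 0 °C
Reagents that add atoms: mCPBA, OOC(=O)c1cccc(Cl)c1
Why: Prilezhaev epoxidation of the most nucleophilic remaining alkene, where the peracid approaches the trisubstituted ring alkene anti to the allylic angelate on C5 and is hydrogen-bond guided by the homoallylic C6–OH on the same α face, sets C3 and C4 with the oxirane cis to C6–OH and trans to C5–OAng.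

**Compound list**
1 | 4-iodotoluene | Cc1ccc(I)cc1 | starting material
2 | (1S,2S)-3-iodo-6-methylcyclohexa-3,5-diene-1,2-diol | CC1=CC=C(I)[C@@H](O)[C@H]1O | intermediate
3 | tributyl(1-ethoxyvinyl)stannane | CCCC[Sn](CCCC)(CCCC)C(=C)OCC | starting material
4 | (1S,2R)-3-(1-ethoxyvinyl)-6-methylcyclohexa-3,5-diene-1,2-diol | CCOC(=C)C1=CC=C(C)[C@H](O)[C@@H]1O | intermediate (not isolated)
5 | 1-[(5S,6R)-5,6-dihydroxy-4-methylcyclohexa-1,3-dien-1-yl]ethan-1-one | CC(=O)C1=CC=C(C)[C@H](O)[C@@H]1O | intermediate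
6 | 1-[(1S,5S,6R)-5,6-dihydroxy-4-methylcyclohex-3-en-1-yl]ethan-1-one | CC(=O)[C@H]1CC=C(C)[C@H](O)[C@@H]1O | intermediate
7 | 1-[(1S,5S,6R)-4-methyl-5,6-bis(triethylsilyloxy)cyclohex-3-en-1-yl]ethan-1-one | CC(=O)[C@H]1CC=C(C)[C@H](O[Si](CC)(CC)CC)[C@@H]1O[Si](CC)(CC)CC | intermediate (not isolated)
8 | 1-[(1S,5S,6R)-4-methyl-5,6-bis(triethylsilyloxy)cyclohex-3-en-1-yl]ethenyl trifluoromethanesulfonate | C=C(OS(=O)(=O)C(F)(F)F)[C@H]1CC=C(C)[C@H](O[Si](CC)(CC)CC)[C@@H]1O[Si](CC)(CC)CC | intermediate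
9 | 4-methylpent-3-en-1-ol | CC(C)=CCCO | starting material
10 | 4-methylpent-3-enal | CC(C)=CCC=O | intermediate
11 | triethyl{[(3R)-6-methyl-2-[(1R,5S,6R)-4-methyl-5,6-bis(triethylsilyloxy)cyclohex-3-en-1-yl]hepta-1,5-dien-3-yl]oxy}silane | C=C([C@@H](CC=C(C)C)O[Si](CC)(CC)CC)[C@H]1CC=C(C)[C@H](O[Si](CC)(CC)CC)[C@@H]1O[Si](CC)(CC)CC | intermediate (not isolated)
12 | (1R,2S,6R)-6-[(3R)-3-hydroxy-6-methylhepta-1,5-dien-2-yl]-3-methylcyclohex-3-ene-1,2-diol | C=C([C@@H](CC=C(C)C)O)[C@H]1CC=C(C)[C@H](O)[C@@H]1O | intermediate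
13 | angelic acid, (2Z)-2-methylbut-2-enoic acid | C/C=C(/C)C(=O)O | starting material
14 | (1R,5R,6R)-6-hydroxy-2-methyl-5-[(3S)-6-methyl-3-{[(2Z)-2-methylbut-2-enoyl]oxy}hepta-1,5-dien-2-yl]cyclohex-2-en-1-yl (2Z)-2-methylbut-2-enoate | C=C([C@H](CC=C(C)C)OC(=O)/C(C)=C\C)[C@H]1CC=C(C)[C@@H](OC(=O)/C(C)=C\C)[C@@H]1O | intermediate
15 | (1R,5R,6R)-5-[(3S)-4-[(2R)-3,3-dimethyloxiran-2-yl]-3-{[(2Z)-2-methylbut-2-enoyl]oxy}but-1-en-2-yl]-6-hydroxy-2-methylcyclohex-2-en-1-yl (2Z)-2-methylbut-2-enoate | C=C([C@H](C[C@H]1OC1(C)C)OC(=O)/C(C)=C\C)[C@H]1CC=C(C)[C@@H](OC(=O)/C(C)=C\C)[C@@H]1O | intermediate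
16 | (1S,2S,3R,4R,6S)-4-[(3S)-4-[(2R)-3,3-dimethyloxiran-2-yl]-3-{[(2Z)-2-methylbut-2-enoyl]oxy}but-1-en-2-yl]-3-hydroxy-1-methyl-7-oxabicyclo[4.1.0]heptan-2-yl (2Z)-2-methylbut-2-enoate | C=C([C@H](C[C@H]1OC1(C)C)OC(=O)/C(C)=C\C)[C@H]1C[C@@H]2O[C@]2(C)[C@@H](OC(=O)/C(C)=C\C)[C@@H]1O | target

**Step count**
Total: 9 steps. Longest linear sequence: 8 steps (1, 2, 3, 4, 6, 7, 8, 9); step 5 is a one-step side branch.

**Three steps most likely to fail, with fallbacks**

Step 3 (1,4- versus 1,6-hydride delivery, and the C1 ratio after equilibration of a β-hydroxy ketone). The fallback sets out from 2 and comes back at 6, carrying an ester instead of a ketone through the reduction. Methoxycarbonylation of 2 (Pd(OAc)2, PPh3, CO 1 atm, MeOH, Et3N, 40 °C) gives methyl (5S,6R)-5,6-dihydroxy-4-methylcyclohexa-1,3-diene-1-carboxylate F1. Mg turnings in MeOH then reduce only the α,β-bond by electron transfer, and the methoxide formed equilibrates C1 cleanly, giving methyl (1S,5S,6R)-5,6-dihydroxy-4-methylcyclohex-3-ene-1-carboxylate F2. MeNH(OMe)·HCl with i-PrMgCl gives (1S,5S,6R)-5,6-dihydroxy-N-methoxy-N,4-dimethylcyclohex-3-ene-1-carboxamide F3, and MeMgBr converts F3 into 6.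

Step 7 (two inversions in one pot; risks are SN2′ attack at the C7 methylene, reaction at C6–OH, or Z to E drift). The fallback sets out from 8 and comes back at 14, separating the two esterifications. The Nozaki–Hiyama–Kishi coupling of 8 with 10 is run with the enantiomeric ligand and Cp2ZrCl2 in place of Et3SiCl, so that aqueous work-up leaves the ring silyl ethers on and gives the bis-silyl (3S)-allylic alcohol F4. Its only free hydroxyl is acylated with retention by the mixed anhydride of angelic acid and 2,4,6-trichlorobenzoyl chloride (Et3N, toluene, 80 °C, no DMAP) to give the bis-silyl C8 angelate F5. HF·pyridine in THF removes both silyl groups to give the C8-angelate cis-diol F6, and a single Mitsunobu reaction with angelic acid, which now has only the allylic C5–OH to invert, gives 14.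

Step 9 (facial selectivity of the last epoxidation rests on two moderate effects). The fallback sets out from 6 and comes back at 16, installing the ring oxirane early under reliable cis direction by the allylic C5–OH. VO(acac)2 with t-BuOOH in CH2Cl2 converts 6 into the α-epoxy ketone diol F7. Silylation as in step 4 gives the bis-silyl epoxy ketone F8 and enol triflation gives the epoxy alkenyl triflate F9. Coupling with 10 as in step 6 gives the tris-silyl epoxy adduct F10 and then, after Bu4NF, the epoxy triol F11. The double Mitsunobu reaction with angelic acid gives the ring-epoxy bis-angelate F12 (the C5 inversion is now next to a quaternary oxirane carbon and will need forcing), and Shi epoxidation of its only trisubstituted alkene gives 16.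

**Further compounds**
F1 | step 3 | methyl (5S,6R)-5,6-dihydroxy-4-methylcyclohexa-1,3-diene-1-carboxylate | COC(=O)C1=CC=C(C)[C@H](O)[C@@H]1O
F2 | step 3 | methyl (1S,5S,6R)-5,6-dihydroxy-4-methylcyclohex-3-ene-1-carboxylate | COC(=O)[C@H]1CC=C(C)[C@H](O)[C@@H]1O
F3 | step 3 | (1S,5S,6R)-5,6-dihydroxy-N-methoxy-N,4-dimethylcyclohex-3-ene-1-carboxamide | CON(C)C(=O)[C@H]1CC=C(C)[C@H](O)[C@@H]1O
F4 | step 7 | (3S)-6-methyl-2-[(1R,5S,6R)-4-methyl-5,6-bis(triethylsilyloxy)cyclohex-3-en-1-yl]hepta-1,5-dien-3-ol | C=C([C@H](CC=C(C)C)O)[C@H]1CC=C(C)[C@H](O[Si](CC)(CC)CC)[C@@H]1O[Si](CC)(CC)CC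
F5 | step 7 | (3S)-6-methyl-2-[(1R,5S,6R)-4-methyl-5,6-bis(triethylsilyloxy)cyclohex-3-en-1-yl]hepta-1,5-dien-3-yl (2Z)-2-methylbut-2-enoate | C=C([C@H](CC=C(C)C)OC(=O)/C(C)=C\C)[C@H]1CC=C(C)[C@H](O[Si](CC)(CC)CC)[C@@H]1O[Si](CC)(CC)CC
F6 | step 7 | (3S)-2-[(1R,5S,6R)-5,6-dihydroxy-4-methylcyclohex-3-en-1-yl]-6-methylhepta-1,5-dien-3-yl (2Z)-2-methylbut-2-enoate | C=C([C@H](CC=C(C)C)OC(=O)/C(C)=C\C)[C@H]1CC=C(C)[C@H](O)[C@@H]1O
F7 | step 9 | ketone diol 6 carrying an α-oxirane across C3–C4, cis to both hydroxyls | CC(=O)[C@H]1C[C@@H]2O[C@]2(C)[C@H](O)[C@@H]1O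
F8 | step 9 | bis(triethylsilyl) ether of F7 | CC(=O)[C@H]1C[C@@H]2O[C@]2(C)[C@H](O[Si](CC)(CC)CC)[C@@H]1O[Si](CC)(CC)CC
F9 | step 9 | enol triflate of F8 (C7 alkenyl triflate, ring α-oxirane) | C=C(OS(=O)(=O)C(F)(F)F)[C@H]1C[C@@H]2O[C@]2(C)[C@H](O[Si](CC)(CC)CC)[C@@H]1O[Si](CC)(CC)CC
F10 | step 9 | tris(triethylsilyl) ether of the (8R) coupling product bearing the ring α-oxirane | C=C([C@@H](CC=C(C)C)O[Si](CC)(CC)CC)[C@H]1C[C@@H]2O[C@]2(C)[C@H](O[Si](CC)(CC)CC)[C@@H]1O[Si](CC)(CC)CC
F11 | step 9 | epoxy triol: 12 carrying the ring α-oxirane across C3–C4 | C=C([C@@H](CC=C(C)C)O)[C@H]1C[C@@H]2O[C@]2(C)[C@H](O)[C@@H]1O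
F12 | step 9 | ring-epoxy bis-angelate: 16 lacking only the side-chain oxirane | C=C([C@H](CC=C(C)C)OC(=O)/C(C)=C\C)[C@H]1C[C@@H]2O[C@]2(C)[C@@H](OC(=O)/C(C)=C\C)[C@@H]1O
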